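Its constants were drawn at random within sensible limits.

The ratio to watch is reagent charged over the intermediate B that the substrate can supply, since each target consumes one of each.

| setting | east | south-west | north-west |
|---|---|---|---|
| substrate | 38 mM | 38 mM | 38 mM |
| reagent | 0.600 equiv | 0.600 equiv | 0.600 equiv |
| temperature | 40 °C | 60 °C | 20 °C |
| time | 25 min | 25 min | 25 min |

    substrate → intermediate A (k1 = 0.0026 s⁻¹, Ea1 = 94.0 kJ mol⁻¹)
    reagent + intermediate A ⇌ intermediate C (K2 = 15 L mol⁻¹, k2 = 3.5 L mol⁻¹ s⁻¹, Ea2 = 43.0 kJ mol⁻¹, ΔH2 = −49.0 kJ mol⁻¹)
    reagent + intermediate B → target (k3 = 3.3 L mol⁻¹ s⁻¹, Ea3 = 54.0 kJ mol⁻¹)
    intermediate A → side product (k4 = 5.4 × 10⁻⁴ s⁻¹, Ea4 = 89.0 kJ mol⁻¹)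
    intermediate A → intermediate B (k5 = 0.012 s⁻¹, Ea5 = 91.0 kJ mol⁻¹)
    (constants at 20 °C)

- at 20 °C the constants are as listed, elsewhere as the activation energies and enthalpies make them

- the flask that comes out highest in amount of target, in percent of the substrate charged, or "all alike" when all lie within 1.5 percentage points (east / south-west / north-west / all alike)
- target at the end, in percent of the substrate charged, east
- target at the end, in percent of the substrate charged, south-west
- target at the end, in percent of the substrate charged, north-west

By hand, at the constants as listed, intermediate A sends 95.7% of its flow to intermediate B. That is more than the reagent charge of 0.600 equiv, so reagent is the limiting reagent. The two branches differ in activation energy by 2.00 kJ mol⁻¹, far below either value, so the share stays close to this in the warmer flasks.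

Two times remain. Since c(substrate) decays exponentially, its integrated loss gives the moment when substrate consumed, multiplied by the share, equals the reagent charge; the mean life of intermediate A, 1.33 min in north-west, is added to it, and the sum is the delivery time: in north-west 7.65 min, against the asked 25 min. In north-west intermediate C gives back its reagent with a half-life of 2.97 s, far shorter than the delivery time, so the reckoning adds no time for it. The reckoning therefore puts target at 60.0% in north-west. The warmer flasks convert substrate faster, which gives 60.0% in east and 60.0% in south-west, with no flask ahead by the margin of 1.5 percentage points.

The forecast gives 60% for east, 60% for south-west, 59.9% for north-west and all alike, holding that “25 min is long enough for this to finish even in the coldest flask”.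

The simulation gives 60.0% in east, 60.0% in south-west and 60.0% in north-west, so all alike. In north-west the asked time is 3.27 delivery times, and reagent stands at 0% of its charge with 33.3% of intermediate B beside it. The forecast's figure for north-west is off by about 5 points once the reading moves down to 8.66 min, and a reading of north-west at 6.0 min, 0.784 of the delivery time, shows target at 41.7% with 29% of the reagent still unbound.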